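**Strategy**

The ten-membered carbocycle is closed last, between the butenolide β-carbon C7 and the ester-bearing carbinol carbon C8 (germacranolide numbering). An intramolecular Nozaki–Hiyama–Kishi reaction of an acyclic keto aldehyde that carries a 4-bromobutenolide turns C7, a vinylogous acyl bromide, into a nucleophilic alkenylchromium that adds to the C8 aldehyde. One operation forms the C7–C8 bond, the ring, the C8 stereocentre and the hydroxyl that later bears the tiglate. It exploits the sp2 carbon C7 of the furanone ring (O–C6–C7=C11–C12) next to oxygenated C8. The precursor is assembled without protecting groups from nerol (C1–C6 with the epoxide), a dibromoacrylate (C7, C11–C13) and a crotylboronate (C8–C10).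

Key step: step 10

Remark: atoms are numbered as in germacranolides: C1 ketone carbon, C4/C5 epoxide carbons, C6 lactone carbinol carbon, C7=C11 butenolide olefin, C8 ester carbinol carbon, C10 methyl-bearing carbon, C12 lactone carbonyl, C13 acetoxymethyl carbon.
Remark: the tartrate-derived (E)-crotylboronate of step 7 is treated as a known stock reagent (made beforehand from trans-2-butene, B(OiPr)3 and D-(−)-diisopropyl tartrate).

**Route**

Step 1
Reactants: 1 ethyl bromopyruvate
Product: 2 ethyl 3-acetoxy-2-oxopropanoate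
Conditions: KOAc, acetone, 0 °C to rt
Reagents that add atoms: potassium acetate CC(=O)[O-].[K+]
Why: Carboxylate alkylation (SN2) at the activated α-bromo ketone carbon installs the C13 acetate; no stereocentre is formed.

Step 2
Reactants: 2 ethyl 3-acetoxy-2-oxopropanoate
Product: 3 ethyl 2-(acetoxymethyl)-3,3-dibromoprop-2-enoate
Conditions: CBr4, PPh3, CH2Cl2, 0 °C
Reagents that add atoms: carbon tetrabromide BrC(Br)(Br)Br
Why: Ramirez dibromomethylenation (the olefination stage of the Corey–Fuchs sequence) of the electrophilic α-keto ester carbonyl by Ph3P=CBr2 gives the gem-dibromoalkene whose CBr2 carbon becomes C7; no stereocentre is formed.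

Step 3
Reactants: 4 nerol
Product: 5 [(2S,3R)-3-methyl-3-(4-methylpent-3-en-1-yl)oxiran-2-yl]methanol
Conditions: Ti(OiPr)4 (cat.), L-(+)-diethyl tartrate (cat.), t-BuOOH, 4 Å molecular sieves, CH2Cl2, −20 °C
Reagents that add atoms: tert-butyl hydroperoxide CC(C)(C)OO
Why: Sharpless asymmetric epoxidation is directed by the allylic hydroxyl and leaves the remote trisubstituted olefin untouched; the L-(+)-tartrate ligand should deliver oxygen to the face that gives the (2S,3R)-epoxide, setting C4 (R) and C5 (S), and the Z olefin geometry fixes the cis relation of C3 and C6 on the oxirane.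

Step 4
Reactants: 5 epoxy alcohol
Product: 6 (2R,3R)-3-methyl-3-(4-methylpent-3-en-1-yl)oxirane-2-carbaldehyde
Conditions: TEMPO (2,2,6,6-tetramethylpiperidin-1-oxyl, cat.), PhI(OAc)2, CH2Cl2, rt
Reagents that add atoms: none
Why: Oxoammonium (TEMPO) oxidation of the primary alcohol to the aldehyde under near-neutral conditions should spare the epoxide, the olefin and the α-stereocentre C5.

Step 5
Reactants: 3 ethyl 2-(acetoxymethyl)-3,3-dibromoprop-2-enoate and 6 epoxy aldehyde
Product: 9 [(5R)-4-bromo-5-[(2S,3R)-3-methyl-3-(4-methylpent-3-en-1-yl)oxiran-2-yl]-2-oxo-2,5-dihydrofuran-3-yl]methyl acetate, via magnesium carbenoid 7 (not isolated), via magnesium alkoxide 8 (not isolated)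
Conditions: 3, i-PrMgCl·LiCl, THF, −78 °C; then 6, −78 to 0 °C; aq. NH4Cl
Reagents that add atoms: none
Why: Chelation-directed bromine–magnesium exchange cis to the ester gives the magnesium carbenoid, whose addition to the epoxy aldehyde should follow the Felkin–Anh (Cornforth) mode anti to the epoxide C–O bond and so set C6 anti to C5, after which the alkoxide closes onto the cis ester (halogen–magnesium exchange, carbonyl addition and lactonization in one pot).

Step 6
Reactants: 9 bromobutenolide with the prenyl terminus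
Product: 11 [(5R)-4-bromo-5-[(2S,3R)-3-methyl-3-(3-oxopropyl)oxiran-2-yl]-2-oxo-2,5-dihydrofuran-3-yl]methyl acetate, via ozonide 10 (not isolated)
Conditions: O3 (1 equiv), CH2Cl2, −78 °C; then Me2S, −78 °C to rt
Reagents that add atoms: ozone [O-][O+]=O
Why: Ozonolysis with reductive work-up: ozone should cleave the electron-rich trisubstituted olefin much faster than the electron-poor brominated butenolide olefin, unmasking C1 as the aldehyde.

Step 7
Reactants: 11 C1 aldehyde
Product: 13 [(5R)-4-bromo-5-[(2S,3R)-3-[(3S,4R)-3-hydroxy-4-methylhex-5-en-1-yl]-3-methyloxiran-2-yl]-2-oxo-2,5-dihydrofuran-3-yl]methyl acetate, via borate ester 12 (not isolated)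
Conditions: (S,S)-diisopropyl tartrate (E)-crotylboronate, 4 Å molecular sieves, toluene, −78 °C; aq. NaHCO3
Reagents that add atoms: diisopropyl (4S,5S)-2-[(E)-but-2-en-1-yl]-1,3,2-dioxaborolane-4,5-dicarboxylate C/C=C/CB1O[C@H](C(=O)OC(C)C)[C@@H](C(=O)OC(C)C)O1
Why: Roush asymmetric crotylboration through a chair Zimmerman–Traxler transition state: the (E)-crotyl unit gives the anti adduct and the (S,S)-tartrate should direct attack to the Re face of the aldehyde, which sets C10 (R) (the C1 carbinol, S, is oxidised later), while the neutral reagent and non-acidic work-up should keep the new C1 hydroxyl from opening the epoxide.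

Step 8
Reactants: 13 homoallylic alcohol
Product: 15 [(5R)-4-bromo-5-[(2S,3R)-3-[(3S,4R)-3,6-dihydroxy-4-methylhexyl]-3-methyloxiran-2-yl]-2-oxo-2,5-dihydrofuran-3-yl]methyl acetate, via organoborane 14 (not isolated)
Conditions: 9-BBN (9-borabicyclo[3.3.1]nonane, excess), THF, 0 °C to rt; then aq. H2O2, pH 7 phosphate buffer, 0 °C
Reagents that add atoms: hydrogen peroxide OO
Why: Brown hydroboration: 9-BBN should add anti-Markovnikov to the monosubstituted olefin only (conjugated bromo olefin, lactone, acetate and epoxide inert), and buffered peroxide oxidises the C–B bond with retention to the primary C8 alcohol without touching C10.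

Step 9
Reactants: 15 diol
Product: 17 [(5R)-4-bromo-5-[(2S,3R)-3-methyl-3-[(4R)-4-methyl-3,6-dioxohexyl]oxiran-2-yl]-2-oxo-2,5-dihydrofuran-3-yl]methyl acetate, via bis(alkoxysulfonium) salt 16 (not isolated)
Conditions: (COCl)2, DMSO, CH2Cl2, −78 °C; then i-Pr2NEt, −78 to −20 °C
Reagents that add atoms: none
Why: Swern oxidation: both hydroxyls are converted to alkoxysulfonium ions at low temperature before base is added, so the 1,4-diol should go to the keto aldehyde without lactol or lactone formation, and the hindered base should leave C10 (α to the new ketone) unepimerised.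

Step 10
Reactants: 17 keto aldehyde
Product: 19 (4R,5S,6S,8S,10R)-13-acetoxy-4,5-epoxy-8-hydroxy-1-oxogermacr-7(11)-en-12,6-olide, via alkenylchromium dichloride 18 (not isolated)
Conditions: CrCl2 (excess), NiCl2 (cat.), degassed DMSO/THF, rt, slow addition of 17 (final 0.003 M); aq. NH4Cl
Reagents that add atoms: none
Why: CrCl2 reduces NiCl2 to zerovalent nickel, which inserts into the C7–Br bond of the vinylogous acyl bromide; transmetalation to trivalent chromium gives alkenylchromium 18, which adds 1,2 to the C8 aldehyde. The closest known reaction type is the intramolecular Nozaki–Hiyama–Kishi coupling of alkenyl halide–aldehydes used to close medium and large carbocycles. The ten-membered ring (C1–C10) closes in a 10-exo-trig mode (carbonyl oxygen outside the ring), and the butenolide geometry is kept because the C7–Cr bond reacts with retention. The new C8 stereocentre is under substrate control: the C5-to-C9 tether should stay on the face of the planar butenolide already occupied by C5 (fixed by C6) while the chromium-bound oxygen lies near the butenolide plane on the C13 side, which should lead to the 8S alkoxide; this is the least secure point of the route. The step needs aldehyde-over-ketone chemoselectivity (inherent to organochromium reagents, although the C1 ketone could close a seven-membered ring), cyclization over oligomerization (slow addition at high dilution) and a C–Cr bond covalent enough not to expel the lactone carboxylate at C6 by β-elimination.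

Step 11
Reactants: 19 macrocyclic 8S alcohol
Product: 20 (4R,5S,6S,8S,10R)-13-acetoxy-4,5-epoxy-1-oxo-8-tigloyloxygermacr-7(11)-en-12,6-olide (CNP0229937.1)
Conditions: tigloyl chloride, pyridine, 4-(dimethylamino)pyridine (cat.), CH2Cl2, 0 °C
Reagents that add atoms: (E)-2-methylbut-2-enoyl chloride C/C=C(\C)C(Cl)=O
Why: Acylation of the secondary allylic alcohol with the acid chloride (nucleophilic catalysis) proceeds with retention at C8, and the weak base pyridine should avoid ketene formation, so the E (tiglate) geometry and C10 are preserved.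

**Compound list**

1 | ethyl bromopyruvate (ethyl 3-bromo-2-oxopropanoate) | CCOC(=O)C(=O)CBr | starting material
2 | ethyl 3-acetoxy-2-oxopropanoate | CCOC(=O)C(=O)COC(C)=O | intermediate
3 | ethyl 2-(acetoxymethyl)-3,3-dibromoprop-2-enoate | CCOC(=O)C(COC(C)=O)=C(Br)Br | intermediate
4 | nerol, (2Z)-3,7-dimethylocta-2,6-dien-1-ol | CC(C)=CCC/C(C)=C\CO | starting material
5 | [(2S,3R)-3-methyl-3-(4-methylpent-3-en-1-yl)oxiran-2-yl]methanol | CC(C)=CCC[C@@]1(C)O[C@H]1CO | intermediate
6 | (2R,3R)-3-methyl-3-(4-methylpent-3-en-1-yl)oxirane-2-carbaldehyde | CC(C)=CCC[C@@]1(C)O[C@H]1C=O | intermediate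
7 | ethyl (E)-2-(acetoxymethyl)-3-bromo-3-(chloromagnesio)prop-2-enoate (Mg cis to the ester) | CCOC(=O)/C(COC(C)=O)=C(/Br)[Mg]Cl | intermediate
8 | open-chain chloromagnesium alkoxide of the adduct of 7 and 6 (C6–O–MgCl, C6 cis to the ethyl ester across C7=C11) | CC(C)=CCC[C@@]1(C)O[C@H]1[C@@H](O[Mg]Cl)/C(Br)=C(/COC(C)=O)C(=O)OCC | intermediate
9 | [(5R)-4-bromo-5-[(2S,3R)-3-methyl-3-(4-methylpent-3-en-1-yl)oxiran-2-yl]-2-oxo-2,5-dihydrofuran-3-yl]methyl acetate | CC(C)=CCC[C@@]1(C)O[C@H]1[C@H]1OC(=O)C(COC(C)=O)=C1Br | intermediate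
10 | secondary ozonide (3,3-dimethyl-1,2,4-trioxolane) of 9 at the terminal olefin | CC1(C)OOC(CC[C@@]2(C)O[C@H]2[C@H]2OC(=O)C(COC(C)=O)=C2Br)O1 | intermediate
11 | [(5R)-4-bromo-5-[(2S,3R)-3-methyl-3-(3-oxopropyl)oxiran-2-yl]-2-oxo-2,5-dihydrofuran-3-yl]methyl acetate | O=CCC[C@@]1(C)O[C@H]1[C@H]1OC(=O)C(COC(C)=O)=C1Br | intermediate
12 | C1 O-borate (diisopropyl (4S,5S)-tartrate dioxaborolane) of 13 | C=C[C@@H](C)[C@@H](OB1O[C@H](C(=O)OC(C)C)[C@@H](C(=O)OC(C)C)O1)CC[C@@]1(C)O[C@H]1[C@H]1OC(=O)C(COC(C)=O)=C1Br | intermediate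
13 | [(5R)-4-bromo-5-[(2S,3R)-3-[(3S,4R)-3-hydroxy-4-methylhex-5-en-1-yl]-3-methyloxiran-2-yl]-2-oxo-2,5-dihydrofuran-3-yl]methyl acetate | C=C[C@@H](C)[C@@H](O)CC[C@@]1(C)O[C@H]1[C@H]1OC(=O)C(COC(C)=O)=C1Br | intermediate
14 | C8 B-alkyl-9-BBN adduct of the C1 O-(9-BBN) borinate of 13 | B1(C2CCCC1CCC2)CC[C@@H](C)[C@@H](OB1C2CCCC1CCC2)CC[C@@]1(C)O[C@H]1[C@H]1OC(=O)C(COC(C)=O)=C1Br | intermediate
15 | [(5R)-4-bromo-5-[(2S,3R)-3-[(3S,4R)-3,6-dihydroxy-4-methylhexyl]-3-methyloxiran-2-yl]-2-oxo-2,5-dihydrofuran-3-yl]methyl acetate | OCC[C@@H](C)[C@@H](O)CC[C@@]1(C)O[C@H]1[C@H]1OC(=O)C(COC(C)=O)=C1Br | intermediate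
16 | bis(dimethylalkoxysulfonium) dichloride of diol 15 (at O1 and O8) | C[S+](C)OCC[C@@H](C)[C@@H](O[S+](C)C)CC[C@@]1(C)O[C@H]1[C@H]1OC(=O)C(COC(C)=O)=C1Br.[Cl-].[Cl-] | intermediate
17 | [(5R)-4-bromo-5-[(2S,3R)-3-methyl-3-[(4R)-4-methyl-3,6-dioxohexyl]oxiran-2-yl]-2-oxo-2,5-dihydrofuran-3-yl]methyl acetate | O=CC[C@@H](C)C(=O)CC[C@@]1(C)O[C@H]1[C@H]1OC(=O)C(COC(C)=O)=C1Br | intermediate
18 | C7 alkenylchromium dichloride derived from 17 | O=CC[C@@H](C)C(=O)CC[C@@]1(C)O[C@H]1[C@H]1OC(=O)C(COC(C)=O)=C1[Cr](Cl)Cl | intermediate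
19 | (4R,5S,6S,8S,10R)-13-acetoxy-4,5-epoxy-8-hydroxy-1-oxogermacr-7(11)-en-12,6-olide | O[C@H]1C[C@@H](C)C(=O)CC[C@@]2(C)O[C@H]2[C@H]2OC(=O)C(COC(C)=O)=C12 | intermediate
20 | (4R,5S,6S,8S,10R)-13-acetoxy-4,5-epoxy-1-oxo-8-tigloyloxygermacr-7(11)-en-12,6-olide (CNP0229937.1) | C/C=C(\C)C(=O)O[C@H]1C[C@@H](C)C(=O)CC[C@@]2(C)O[C@H]2[C@H]2OC(=O)C(COC(C)=O)=C12 | target

**Step count and risks**

Total step count: 11. Longest linear sequence: 9 steps (nerol 4 to target 20, steps 3–11).

Steps most likely to fail:

1. Step 10. The alkenylchromium may attack the opposite face of the C8 aldehyde, so that the ring closes mainly to the C8 epimer. Fallback: setting out from 17, the same coupling would then deliver (4R,5S,6S,8R,10R)-13-acetoxy-4,5-epoxy-8-hydroxy-1-oxogermacr-7(11)-en-12,6-olide F1. F1 is esterified under Mitsunobu conditions (tiglic acid, PPh3, diisopropyl azodicarboxylate, toluene, 0 °C), which installs the tiglate with inversion at C8 in one operation and returns to the route at target 20. The retentive acylation of step 11 is thereby replaced by an invertive SN2 esterification.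

2. Step 5. The organomagnesium conditions may remove or transfer the acetyl group of 3 during exchange, addition or lactonization. Fallback: setting out from 3 and 6, the acetate is exchanged for a silyl ether before the union and restored after it.
   - Acid-catalysed ethanolysis of 3 (HCl in ethanol) gives ethyl 3,3-dibromo-2-(hydroxymethyl)prop-2-enoate F2.
   - Silylation (t-BuMe2SiCl, imidazole, DMF) gives ethyl 3,3-dibromo-2-{[(tert-butyldimethylsilyl)oxy]methyl}prop-2-enoate F3.
   - Bromine–magnesium exchange (i-PrMgCl·LiCl, THF, −78 °C) gives ethyl (E)-3-bromo-2-{[(tert-butyldimethylsilyl)oxy]methyl}-3-(chloromagnesio)prop-2-enoate F4.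
   - F4 adds to 6 to give the open-chain chloromagnesium alkoxide F5, which lactonizes to (5R)-4-bromo-3-{[(tert-butyldimethylsilyl)oxy]methyl}-5-[(2S,3R)-3-methyl-3-(4-methylpent-3-en-1-yl)oxiran-2-yl]furan-2(5H)-one F6.
   - Desilylation (HF·pyridine, THF, 0 °C) gives (5R)-4-bromo-3-(hydroxymethyl)-5-[(2S,3R)-3-methyl-3-(4-methylpent-3-en-1-yl)oxiran-2-yl]furan-2(5H)-one F7.
   - Acetylation (Ac2O, pyridine) returns to the route at 9.

3. Step 8. During the oxidative work-up, hydroperoxide may add to the brominated butenolide carbon C7 (addition–elimination) or cleave the acetate. Fallback: setting out from 13, hydroboration with 9-BBN is run as before to organoborane 14. The borane is then oxidised directly with pyridinium chlorochromate (NaOAc, CH2Cl2), a known direct oxidation of organoboranes and borinate esters to carbonyl compounds. This returns to the route at keto aldehyde 17 and bypasses diol 15, any peroxide and the separate diol oxidation.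

**Further compounds**

F1 | step 10 | (4R,5S,6S,8R,10R)-13-acetoxy-4,5-epoxy-8-hydroxy-1-oxogermacr-7(11)-en-12,6-olide | O[C@@H]1C[C@@H](C)C(=O)CC[C@@]2(C)O[C@H]2[C@H]2OC(=O)C(COC(C)=O)=C12
F2 | step 5 | ethyl 3,3-dibromo-2-(hydroxymethyl)prop-2-enoate | CCOC(=O)C(CO)=C(Br)Br
F3 | step 5 | ethyl 3,3-dibromo-2-{[(tert-butyldimethylsilyl)oxy]methyl}prop-2-enoate | CCOC(=O)C(CO[Si](C)(C)C(C)(C)C)=C(Br)Br
F4 | step 5 | ethyl (E)-3-bromo-2-{[(tert-butyldimethylsilyl)oxy]methyl}-3-(chloromagnesio)prop-2-enoate | CCOC(=O)/C(CO[Si](C)(C)C(C)(C)C)=C(/Br)[Mg]Cl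
F5 | step 5 | open-chain chloromagnesium alkoxide of the adduct of F4 and 6 | CC(C)=CCC[C@@]1(C)O[C@H]1[C@@H](O[Mg]Cl)/C(Br)=C(/CO[Si](C)(C)C(C)(C)C)C(=O)OCC
F6 | step 5 | (5R)-4-bromo-3-{[(tert-butyldimethylsilyl)oxy]methyl}-5-[(2S,3R)-3-methyl-3-(4-methylpent-3-en-1-yl)oxiran-2-yl]furan-2(5H)-one | CC(C)=CCC[C@@]1(C)O[C@H]1[C@H]1OC(=O)C(CO[Si](C)(C)C(C)(C)C)=C1Br
F7 | step 5 | (5R)-4-bromo-3-(hydroxymethyl)-5-[(2S,3R)-3-methyl-3-(4-methylpent-3-en-1-yl)oxiran-2-yl]furan-2(5H)-one | CC(C)=CCC[C@@]1(C)O[C@H]1[C@H]1OC(=O)C(CO)=C1Br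
F0 | step 8 | none | none
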